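(Readings and results were generated by integration with made-up constants.)

In every run, starting material, in whatever form and counted per molecule charged, plus product stays at the charge, and each product made costs one coupling partner.

| flask | starting material | coupling partner | time |
|---|---|---|---|
| birch | 0.400 M | 0.800 M |  |
| ash | 0.200 M | 0.600 M |  |
| oak | 1.20 M | 0.800 M |  |
| larch | 0.400 M | 0.260 M | 20 min |

| birch run: time / min | birch run: [product] / M | ash run: time / min | ash run: [product] / M | oak run: time / min | oak run: [product] / M |
|---|---|---|---|---|---|
| 1.5 | 0.0403 | 1.5 | 0.0186 | 1.5 | 0.0795 |
| 4.6 | 0.0965 | 4.6 | 0.0544 | 4.6 | 0.1789 |
| 8.8 | 0.1470 | 8.8 | 0.0721 | 8.8 | 0.2564 |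
| 14 | 0.1832 | 14 | 0.0950 | 14 | 0.2982 |
| 20 | 0.1946 | 20 | 0.1082 | 20 | 0.3131 |

(readings scatter by 0.002 M)

- Overall: starting material + coupling partner -> product.
- Constant volume, constant temperature.
- What is held in complexes is read along with the free species.
- An order is taken over about fifteen percent of the charge, up and down.

1. reaction order in [starting material] at the outset, round the charge of the birch run, defined at two percent of the starting material turned into product (one fixed amount of product, the same in the runs compared)
2. reaction order in [coupling partner] at the outset, round the charge of the birch run, defined at two percent of the starting material turned into product
3. product in the larch run at 20 min, as a share of the starting material charged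

Oak holds 3.00 times the starting material of birch at the same coupling partner, yet its first reading is 1.97 times that of birch, less than the charge ratio. I write n = 0.618, the apparent order in starting material: the power to which the early rate follows the charge, here the logarithm of the reading ratio over that of the charge ratio.

Ash has half the starting material of birch, which by n costs a factor of 0.651. Its first reading is 0.462 of birch's, and putting the rest on the partner ratio of 0.750 gives an order of 1.20. That ash reading has a scatter of 10.8%, so I commit to order one, matching one partner per product.

Larch has the starting material of birch and 0.325 of its partner, which is the limiting reagent there. Birch scaled by that factor gives 0.0632 M at 20 min, or 15.8%.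

The weak link is that scaling lets larch's starting material fall as birch's does. When half of the product of 20 min is made, I reckon birch at 0.303 M of starting material in all forms and larch, by the scaled estimate, at 0.368 M, so by n I raise the larch rate by a factor of 1.13 and commit to 17.9%.

The forecast, which says of the starting material that “Tripling starting material only doubles the rate”, gives 0.7 for that order, 0.7 for the order in partner and 24% for larch, and each of these differs from my own figure.

The flask gives orders of 0.62 and 1.0, and 19.0% for larch, above my 17.9%.

    starting material + coupling partner ⇌ product + by-product (0.2730 M⁻¹ min⁻¹, 0.05826 M⁻¹ min⁻¹)
    2 starting material ⇌ idle substrate dimer, settled at all times (7.390 M⁻¹)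
    coupling partner → lost reagent (0.06180 min⁻¹)

The order below one comes from the pairing of starting material into idle substrate dimer: without that pairing it is 1.0. With the pairing settled at 7.39 M⁻¹, birch starts with 0.134 M free and oak with 0.253 M, a ratio of 1.89. Ash, whose readings did not enter n, starts with 0.0873 M free, which is 0.651 of birch's, where n gives 0.651.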